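## Analysis of the target

The target is a daucane-type sesquiterpenoid ester: a cycloheptene fused to a cyclopentane (bicyclo[5.3.0]decene, a hydroazulene) whose C10 oxygen carries a 4-hydroxybenzoyl group. The atoms are numbered C1 (methyl on C2), C2=C3 (trisubstituted alkene), C4 (CH2), C5 (quaternary ring-fusion carbon with the angular methyl), C6 (secondary carbinol), C7 (CH2), C8 (tertiary carbinol with isopropyl), C9 (ring-fusion CH), C10 (acyloxy carbon) and C11 (CH2 joined to C2). The seven-membered ring is C2–C3–C4–C5–C9–C10–C11, the five-membered ring is C5–C6–C7–C8–C9, and β means the face of the angular methyl. There are five stereocentres: the C5 methyl is β and the C9 hydrogen α (trans fusion), the C6 and C8 hydroxyls are both β (a cis-1,3-diol, isopropyl α), and the C10 acyloxy group is α, anti to the C8 hydroxyl. The tertiary C8 hydroxyl is β to both C6 and C10, so a carbonyl at either position is a β-ketol open to retro-aldol cleavage and dehydration. The aryl ester is base-labile, and the C2=C3 alkene is β,γ to C10 and will move into conjugation whenever C10 is a ketone under equilibrating conditions. The difficulty lies in the quaternary C5 flanked by C6 and C9, the trans 5–7 fusion, the three differentiated oxygens and the position of the alkene. The strategy rests on one feature: C6–C7–C8, oxygenated at both ends, bridges C5 and C9, which are the β- and α-carbons of a C10 carbonyl, and the two methyl-bearing carbons C5 and C2 sit symmetrically about C10. A three-carbon unit with a nucleophilic C6 and an electrophilic C8 can therefore be laid across one enone of a symmetric cycloheptadienone.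

## Retrosynthetic reasoning

**20 ⇒ 19 (phenol O–allyl bond).** The phenol is carried as an allyl ether. It survives amide bases, trivalent titanium and borohydride, and it comes off under neutral zerovalent-palladium catalysis that touches neither the benzoate nor the alkene.

**19 ⇒ 18 (C6–H bond).** The C6 carbinol is traced to a cyclopentanone. C6 is next to the quaternary C5, so a small hydride is steered to the α face by the angular methyl, which gives the β-alcohol. The forward step must avoid base, because 18 is a β-ketol.

**18 ⇒ 16 (C6=O from C6–NO2).** The C6 carbonyl is unmasked from a secondary nitro group by a reductive Nef reaction. Keeping C6 at the nitro level until C10 is reduced and acylated means that the molecule never carries carbonyls at C6 and C10 on either side of the C8 carbinol at once.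

**16 ⇒ 14 + 15 (acyl C–O bond at C10).** The ester is cut at the acyl oxygen. In 14 the C10 hydroxyl is the only secondary alcohol, so no protecting group is needed on the tertiary C8 hydroxyl, and 15 is a commercial acid.

**14 ⇒ 13 (C10–H bond).** The C10 carbinol comes from the C10 ketone. The C8 hydroxyl is cis to the C9–C10 bond on the cyclopentane and can deliver hydride internally, which gives the required anti-1,3-diol.

**13 ⇒ 11 (alkene transposition, C2=C11 to C2=C3).** No skeletal bond is cut. The β,γ-enone is reached from the conjugated enone by kinetic α-protonation of its extended dienolate. This is done at the ketone stage because it is the only stage at which C11 and C3 are both acidifiable.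

**11 ⇒ 7 + 9 (C5–C6 and C8–C9).** Both bonds of the cyclopentane that do not belong to the seven-membered ring system of 7 are cut. This is the (3+2) Michael–aldol disconnection. It makes the ring, the quaternary centre and three further stereocentres from two achiral partners, with C10 and both ring oxygens already at the right oxidation level. Cutting C6–C7 or C7–C8 instead would require a stereodefined C5/C9/C8 array beforehand. The forward reaction must create the congested C5–C6 bond with face control and then close the ring by aldol addition.

**7 ⇒ 5 ⇒ 4 ⇒ 1 + 2 (two C=C bonds, then C–C bonds of a (4+3) cycloadduct).** The dienone is the double β-elimination product of the oxygen-bridged ketone 5 (through 6). 5 is the hydrogenated (4+3) adduct 4 of furan 1 and the oxyallyl cation from 2. The furan is locked s-cis and puts both methyls and the latent unsaturation in place, so no later redox adjustment is needed. An open-chain diene would be a poorer (4+3) partner and would require two dehydrogenations.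

**9 ⇒ 8 (C–N bond).** C6–C7–C8 has only three carbons, so 9 is a β-nitro ketone. It is the conjugate hydronitration product of vinyl ketone 8. The Michael adduct of a nitroalkane and 8 would be one carbon too long.

## Alternatives that were turned down

**Alternative 1:** The disconnection is C5–C9 plus C11–C2, which opens both rings. The acyclic dienyl chloromethyl ketone A1 is ionised (Et3N/LiClO4) to an oxyallyl cation spanning C9–C10–C11, which is trapped by the tethered C5=C4–C3=C2 diene to give the bicyclic ketone A2.
- For: both rings, two C–C bonds, the quaternary C5 and the fusion carbon C9 arise in one step, and the seven-membered ring is made by cycloaddition.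
- Against: A1 must already hold the C6 and C8 stereocentres, including the tertiary silyl ether, on an open chain, so the asymmetric work moves into a long linear precursor synthesis. The trans fusion has to be relayed through a three-atom tether with two bulky silyloxy groups and a trisubstituted diene terminus. A2 also has its alkene at C3=C4 and a stereocentre at C2 that is later destroyed, so it still needs an alkene shift next to a C10 ketone.
- Comparison: this alternative is stronger in ring construction, and it avoids forming a quaternary centre by conjugate addition. The chosen route offers instead two achiral partners (7 and 9) and a catalytic source of chirality, and it faces the same alkene-position problem no worse than A2 does.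

**Alternative 2:** The disconnection is C11–C2, closing the seven-membered ring last. The cyclopentane A3 carries a (Z)-vinyl iodide arm and an N-acyloxyphthalimide arm. It is reduced at the cathode with NiCl2·glyme/2,2'-bipyridine; the C11 radical set free by decarboxylation is captured and coupled with the vinyl iodide to give A4.
- For: the C2=C3 alkene is placed exactly and cannot migrate. On this point it is stronger than the chosen route, which needs a kinetic deconjugation. The coupling also tolerates the free tertiary alcohol.
- Against: all five stereocentres, including the C5/C9/C10 triad, must be assembled on A3 beforehand. A seven-membered ring must be closed by an organonickel/radical step that competes with simple reduction at C11 and with 6-exo addition to the vinyl iodide. A4 then needs a protecting-group exchange at C10 (ether to ester) and a desilylation.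
- Comparison: the chosen route is shorter and creates four stereocentres in the step that builds the ring. Alternative 2 concentrates risk in one late bond, but only after a long sequence.

**Alternative 3:** The disconnection is C7–C8 inside the cyclopentane. The diazoketone A5 is decomposed by Rh2(OAc)4, and the C7 carbenoid inserts into the ether-activated C8–H bond with retention to give the C6 ketone A6.
- For: 1,5-insertion into an oxygen-activated methine is the preferred mode, and the C6 ketone, the ester and the alkene are all in place in A6. No Nef reaction and no deconjugation are needed, which is a real advantage over the chosen route.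
- Against: the C2=C3 alkene is γ,δ to the carbenoid carbon (C7–C6–C5–C4–C3), so intramolecular cyclopropanation is expected to compete strongly. The C10–H bond is also 1,5-related. A5 requires a cycloheptene with a quaternary C5, a C9/C10 pair and an exocyclic C8 stereocentre, all set in advance.
- Comparison: alternative 3 is cleaner in its end game. The chosen route is stronger in how the stereocentres are generated and has no carbenoid/alkene chemoselectivity problem.

Key step: step 5

Remark on catalyst sense: the pseudoenantiomer of the cinchona amine is chosen to give the C5 configuration drawn for 11.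

Remark on supply: 8 and 15 are taken as commercial; 9 is used soon after it is made and kept free of base.

## Route

Step 1
Reactants: 1 2,5-dimethylfuran; 2 1,1,3,3-tetrabromopropan-2-one
Product: 4 1,5-dimethyl-8-oxabicyclo[3.2.1]oct-6-en-3-one (meso), via 2,4-dibromo-1,5-dimethyl-8-oxabicyclo[3.2.1]oct-6-en-3-one 3 (not isolated)
Conditions: Zn, B(OEt)3, THF, rt; then Zn–Cu couple, NH4Cl, MeOH, rt
Reagents that add atoms: none
Why: Reductive (4+3) cycloaddition: zinc converts 2 into a dibromo oxyallyl cation (the borate ester traps the zinc enolate), which adds across the 2,5-positions of the s-cis-locked furan 1 to give 3. Zinc–copper couple in buffered methanol then removes both α-bromines. The oxygen bridge allows only one (meso) arrangement of the bridgehead methyls, and these centres are erased in step 3.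

Step 2
Reactants: 4 1,5-dimethyl-8-oxabicyclo[3.2.1]oct-6-en-3-one
Product: 5 1,5-dimethyl-8-oxabicyclo[3.2.1]octan-3-one (meso)
Conditions: H2 (1 atm), Pd/C, EtOAc, rt
Reagents that add atoms: none
Why: Heterogeneous hydrogenation of the strained disubstituted bicyclic alkene is fast and leaves the ketone and the bridging ether untouched. The product is meso, so no selectivity question arises.

Step 3
Reactants: 5 1,5-dimethyl-8-oxabicyclo[3.2.1]octan-3-one
Product: 7 3,6-dimethylcyclohepta-2,6-dien-1-one, via 6-hydroxy-3,6-dimethylcyclohept-2-en-1-one 6 (not isolated)
Conditions: TsOH·H2O (cat.), toluene, reflux, Dean–Stark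
Reagents that add atoms: none
Why: Acid-catalysed β-elimination (retro-oxa-Michael) through the enol opens the tertiary ether bridge to the β-hydroxy enone 6, and the same elimination of the tertiary β-hydroxyl through the enol on the other side gives the second enone. Each elimination can only place the new C=C between an α-carbon and a methyl-bearing β-carbon, and azeotropic removal of water drives the sequence to the cross-conjugated dienone.

Step 4
Reactants: 8 4-methylpent-1-en-3-one
Product: 9 2-methyl-5-nitropentan-3-one
Conditions: NaNO2, AcOH, THF, rt
Reagents that add atoms: sodium nitrite, [Na+].[O-]N=O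
Why: Conjugate addition of nitrite through nitrogen (hydronitration) to the unhindered vinyl ketone under acetic acid buffering gives the β-nitro ketone directly. The weakly acidic medium holds back the reverse E1cB loss of nitrous acid; a nitroalkane Michael addition is not usable because it would put one carbon too many between the nitro group and the ketone.

Step 5
Reactants: 7 3,6-dimethylcyclohepta-2,6-dien-1-one; 9 2-methyl-5-nitropentan-3-one
Product: 11 bicyclic nitro ketol enone (8β-hydroxy-8α-isopropyl-2,5β-dimethyl-6β-nitro-9α-H-bicyclo[5.3.0]dec-2(11)-en-10-one; analysis numbering), via Michael adduct 3,6-dimethyl-6-(4-methyl-1-nitro-3-oxopentyl)cyclohept-2-en-1-one 10 (not isolated)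
Conditions: 9-amino-9-deoxy-epi-quinine or 9-amino-9-deoxy-epi-quinidine (20 mol %; the pseudoenantiomer that gives 11), 2-fluorobenzoic acid (40 mol %), toluene (concentrated, 7 in excess), 40 °C
Reagents that add atoms: none
Why: The primary amine condenses with 7 to a cross-conjugated iminium ion, the quinuclidine/carboxylate pair deprotonates 9 at C6, and the nitronate carbon adds to C5 (nitro-Michael addition) to give the enamine of 10, whose nucleophilic carbon is C9. This enamine adds to the C8 ketone and hydrolysis of the resulting iminium ion releases 11 and the catalyst; the closest known reaction type is the amine-catalysed domino Michael–aldol annulation, together with primary-amine-catalysed additions of nitroalkanes to β-substituted cycloalkenones that create quaternary centres. The cyclopentane closes in a 5-(enolexo)-exo-trig aldol addition, a favoured mode. C5 is set by the catalyst: the two enone arms of 7 are exchanged by its twofold axis, so the choice to be made is between the two faces of the β-carbon (the arms differ only in the iminium ion, as syn and anti), and the cinchona framework shields one of them. C8 and C9 arise in the aldol step and should settle under thermodynamic control, because the aldol is reversible under amine–acid catalysis and C9 stays epimerisable next to C10: the isopropyl group goes anti to the angular methyl and anti to C10, which leaves the C8 hydroxyl syn to the C10 carbonyl (hydrogen bond) and makes the ring fusion trans. C6 equilibrates through the nitronate and is removed in step 9. The step needs mono-annulation and survival of the β-nitro ketone: once C9 is substituted, condensation of the amine with the hindered C10 ketone is slow, so the second enone is left alone, and the weakly basic buffered medium keeps E1cB loss of nitrous acid from 9 slow.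

Step 6
Reactants: 11 bicyclic nitro ketol enone
Product: 13 β,γ-unsaturated nitro ketol (8β-hydroxy-8α-isopropyl-2,5β-dimethyl-6β-nitro-9α-H-bicyclo[5.3.0]dec-2-en-10-one; analysis numbering), via trilithium nitronate–alkoxide–dienolate trianion 12 (not isolated)
Conditions: LiN(i-Pr)2 (3.5 equiv), THF, −78 °C (inverse addition), then −40 °C; AcOH, THF, −78 °C
Reagents that add atoms: none
Why: Inverse addition to excess amide base turns 11 at once into the trianion 12: nitronate (which blocks retro-Michael cleavage), alkoxide and, by γ-deprotonation at the ring methylene C3 that lies cis to the carbonyl, the extended dienolate (which blocks retro-aldol cleavage); the α′ hydrogen at C9 is a shielded methine next to the alkoxide. Kinetic protonation of an extended dienolate takes place at its α-carbon, here C11, so the cold acetic acid quench gives the β,γ-unsaturated ketone (classical deconjugation of enones through their dienolates). C6 is reprotonated from the face anti to the angular methyl and is erased in step 9 in any case.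

Step 7
Reactants: 13 β,γ-unsaturated nitro ketol
Product: 14 nitro diol (8α-isopropyl-2,5β-dimethyl-6β-nitro-9α-H-bicyclo[5.3.0]dec-2-ene-8β,10α-diol; analysis numbering)
Conditions: Me4NBH(OAc)3, MeCN/AcOH, −35 °C
Reagents that add atoms: none
Why: Hydroxyl-directed reduction (Evans–Saksena): the C8 hydroxyl, which is cis to the C9–C10 bond, replaces an acetate on boron and hydride is delivered through a six-membered transition state to the face of the C10 carbonyl on which the C8 oxygen lies, which sets C10 with its hydroxyl α, anti to the C8 hydroxyl. The reagent does not reduce an unactivated ketone intermolecularly, and at −35 °C the weakly acidic medium should not reconjugate the C2=C3 alkene.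

Step 8
Reactants: 14 nitro diol; 15 4-(prop-2-en-1-yloxy)benzoic acid
Product: 16 nitro ester (10α-[4-(allyloxy)benzoyloxy]-8β-hydroxy-8α-isopropyl-2,5β-dimethyl-6β-nitro-9α-H-bicyclo[5.3.0]dec-2-ene; analysis numbering)
Conditions: DCC, DMAP, CH2Cl2, 0 °C → rt
Reagents that add atoms: none
Why: Carbodiimide/DMAP (Steglich) esterification acylates the only secondary hydroxyl; the tertiary C8 hydroxyl is inert under these conditions. No strong base is present, so the nitro group, the alkene and the allyl ether are not affected and no stereocentre is touched.

Step 9
Reactants: 16 nitro ester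
Product: 18 C6 ketone (10α-[4-(allyloxy)benzoyloxy]-8β-hydroxy-8α-isopropyl-2,5β-dimethyl-9α-H-bicyclo[5.3.0]dec-2-en-6-one; analysis numbering), via potassium C6-nitronate 17 (not isolated)
Conditions: KN(SiMe3)2 (1.05 equiv), THF, −78 → −20 °C; then TiCl3 (aq.), NH4OAc buffer (pH 5–6), THF/H2O, 0 °C → rt
Reagents that add atoms: water, O
Why: Reductive Nef reaction: one equivalent of a non-nucleophilic amide gives the nitronate 17 without attacking the aryl ester, and buffered aqueous TiCl3 reduces it through the oxime to the imine, which hydrolyses at pH 5–6 to the ketone. The buffered medium spares the tertiary β-ketol, the alkene and the allyl ether, and C5 is quaternary, so no stereocentre can epimerise.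

Step 10
Reactants: 18 C6 ketone
Product: 19 diol ester (6β,8β-dihydroxy-8α-isopropyl-2,5β-dimethyl-9α-H-bicyclo[5.3.0]dec-2-en-10α-yl 4-(allyloxy)benzoate; analysis numbering)
Conditions: NaBH4, CeCl3·7H2O, MeOH, −78 → −40 °C
Reagents that add atoms: none
Why: Substrate-controlled borohydride reduction under Luche conditions: as in 17-keto steroids, hydride approaches the cyclopentanone anti to the adjacent angular methyl, here also anti to the pseudo-axial C8 hydroxyl, so the new hydroxyl is β and cis to both. A boron chelate between the C6 carbonyl and the C8 hydroxyl cannot form across a cyclopentanone, so the syn-1,3-diol is reached by steric control and not by chelation. The cold, non-basic medium avoids E1cB dehydration of the β-ketol and leaves the aryl ester alone.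

Step 11
Reactants: 19 diol ester
Product: 20 6β,8β-dihydroxy-8α-isopropyl-2,5β-dimethyl-9α-H-bicyclo[5.3.0]dec-2-en-10α-yl 4-hydroxybenzoate (CNP0215209.2; analysis numbering)
Conditions: Pd(PPh3)4 (5 mol %), morpholine, THF, rt
Reagents that add atoms: none
Why: Tsuji–Trost deallylation: zerovalent palladium ionises the aryl allyl ether to a π-allyl complex and the phenoxide, and morpholine takes up the allyl group. The benzoate ester, both free hydroxyls and the trisubstituted alkene are inert, and no stereocentre is involved.

## Compound list

1 | 2,5-dimethylfuran | Cc1ccc(C)o1 | starting material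
2 | 1,1,3,3-tetrabromopropan-2-one | BrC(Br)C(=O)C(Br)Br | starting material
3 | 2,4-dibromo-1,5-dimethyl-8-oxabicyclo[3.2.1]oct-6-en-3-one (mixture of bromide epimers) | C[C@@]12C=C[C@@](C)(O1)C(Br)C(=O)C2Br | intermediate
4 | 1,5-dimethyl-8-oxabicyclo[3.2.1]oct-6-en-3-one (meso) | C[C@@]12C=C[C@@](C)(O1)CC(=O)C2 | intermediate
5 | 1,5-dimethyl-8-oxabicyclo[3.2.1]octan-3-one (meso) | C[C@@]12CC[C@@](C)(O1)CC(=O)C2 | intermediate
6 | 6-hydroxy-3,6-dimethylcyclohept-2-en-1-one (racemic) | CC1=CC(=O)CC(C)(O)CC1 | intermediate
7 | 3,6-dimethylcyclohepta-2,6-dien-1-one | CC1=CC(=O)C=C(C)CC1 | intermediate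
8 | 4-methylpent-1-en-3-one | C=CC(=O)C(C)C | starting material
9 | 2-methyl-5-nitropentan-3-one | CC(C)C(=O)CC[N+](=O)[O-] | intermediate
10 | Michael adduct, 3,6-dimethyl-6-(4-methyl-1-nitro-3-oxopentyl)cyclohept-2-en-1-one (C5 and C6 as in 11) | CC1=CC(=O)C[C@](C)([C@@H](CC(=O)C(C)C)[N+](=O)[O-])CC1 | intermediate
11 | bicyclic nitro ketol enone, 8β-hydroxy-8α-isopropyl-2,5β-dimethyl-6β-nitro-9α-H-bicyclo[5.3.0]dec-2(11)-en-10-one (analysis numbering) | CC1=CC(=O)[C@H]2[C@](O)(C(C)C)C[C@@H]([N+](=O)[O-])[C@]2(C)CC1 | intermediate
12 | trilithium nitronate–alkoxide–dienolate trianion of 11 (C6 nitronate, C8 alkoxide, C10 dienolate with C10=C11 and C2=C3) | [Li+].[Li+].[Li+].CC1=CC[C@@]2(C)C(=[N+]([O-])[O-])C[C@@]([O-])(C(C)C)[C@@H]2C([O-])=C1 | intermediate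
13 | β,γ-unsaturated nitro ketol, 8β-hydroxy-8α-isopropyl-2,5β-dimethyl-6β-nitro-9α-H-bicyclo[5.3.0]dec-2-en-10-one (analysis numbering) | CC1=CC[C@@]2(C)[C@H]([N+](=O)[O-])C[C@@](O)(C(C)C)[C@@H]2C(=O)C1 | intermediate
14 | nitro diol, 8α-isopropyl-2,5β-dimethyl-6β-nitro-9α-H-bicyclo[5.3.0]dec-2-ene-8β,10α-diol (analysis numbering) | CC1=CC[C@@]2(C)[C@H]([N+](=O)[O-])C[C@@](O)(C(C)C)[C@@H]2[C@@H](O)C1 | intermediate
15 | 4-(prop-2-en-1-yloxy)benzoic acid | C=CCOc1ccc(cc1)C(=O)O | starting material
16 | nitro ester, C10α 4-(allyloxy)benzoate of 14 | CC1=CC[C@@]2(C)[C@H]([N+](=O)[O-])C[C@@](O)(C(C)C)[C@@H]2[C@@H](OC(=O)c2ccc(OCC=C)cc2)C1 | intermediate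
17 | potassium C6-nitronate of 16 | [K+].CC1=CC[C@@]2(C)C(=[N+]([O-])[O-])C[C@@](O)(C(C)C)[C@@H]2[C@@H](OC(=O)c2ccc(OCC=C)cc2)C1 | intermediate
18 | C6 ketone, 10α-[4-(allyloxy)benzoyloxy]-8β-hydroxy-8α-isopropyl-2,5β-dimethyl-9α-H-bicyclo[5.3.0]dec-2-en-6-one (analysis numbering) | CC1=CC[C@@]2(C)C(=O)C[C@@](O)(C(C)C)[C@@H]2[C@@H](OC(=O)c2ccc(OCC=C)cc2)C1 | intermediate
19 | diol ester, 6β,8β-dihydroxy-8α-isopropyl-2,5β-dimethyl-9α-H-bicyclo[5.3.0]dec-2-en-10α-yl 4-(allyloxy)benzoate (analysis numbering) | CC1=CC[C@@]2(C)[C@H](O)C[C@@](O)(C(C)C)[C@@H]2[C@@H](OC(=O)c2ccc(OCC=C)cc2)C1 | intermediate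
20 | 6β,8β-dihydroxy-8α-isopropyl-2,5β-dimethyl-9α-H-bicyclo[5.3.0]dec-2-en-10α-yl 4-hydroxybenzoate, CNP0215209.2 (analysis numbering) | CC1=CC[C@@]2(C)[C@H](O)C[C@@](O)(C(C)C)[C@@H]2[C@@H](OC(=O)c2ccc(O)cc2)C1 | target

## Step count and least certain steps

Total step count: 11. Longest linear sequence: 10 steps (steps 1–3 and 5–11); step 4 is a one-step side branch.

**Step 5 (key step).** The C–C bond at the fully substituted C5 forms slowly. During that time the β-nitro ketone unit, in 9 or in the open adduct 10, can lose nitrous acid by E1cB and consume the nitro partner. Face selection at C5 may also erode at the temperature needed, and the ketol may dehydrate or stop at a kinetic ring-fusion epimer. The fallback separates the two bond formations. Starting from 9, the ketone is masked (1,2-bis(trimethylsilyloxy)ethane, cat. TMSOTf, CH2Cl2, −78 °C) as 2-(2-nitroethyl)-2-(propan-2-yl)-1,3-dioxolane F1, which cannot eliminate. F1 is added to 7 in a separate nitro-Michael reaction (the same amine–acid catalyst or a bifunctional amine–thiourea, at high concentration) to give the dioxolane-protected Michael adduct F2. Mild aqueous acid (PPTS, acetone/H2O) then frees the C8 ketone, so the sequence comes back to the route at 10, which is closed to 11 with pyrrolidinium acetate.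

**Step 6.** Deprotonation may occur at the α′ methine C9 or at the C1 methyl instead of C3. That would return conjugated enone, epimerise the ring fusion or give the exocyclic isomer. Retro-aldol opening can also intervene at the dianion stage before the dienolate is formed. The fallback replaces the strong base by soft enolisation. Starting from 11, TMSOTf/Et3N (CH2Cl2, 0 °C → rt, equilibrating) should give the tris(trimethylsilyl) derivative F3 (C10 silyl dienol ether with C10=C11 and C2=C3, C8 silyl ether, C6 silyl nitronate). Treatment with TBAF/AcOH in THF at −78 °C releases the dienolate in the presence of the proton source, protonates C11, and removes the other two silyl groups. This returns to the route at 13.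

**Step 7.** The tertiary C8 hydroxyl may exchange onto boron too slowly. The hindered C10 ketone would then stay unreduced while the acidic medium slowly moves the alkene back into conjugation. The fallback uses external delivery under neutral, cold conditions (NaBH4, CeCl3·7H2O, MeOH, −78 °C), starting from 13. If this gives 14, the route continues unchanged. If it gives the C10 epimer, the 10β-alcohol F4, a Mitsunobu esterification with 15 (PPh3, DIAD, THF) inverts C10 while forming the ester. Steps 7 and 8 are thus merged and the route is rejoined at 16.

**Step 9.** Nitronate formation at the neopentyl C6 may be slow, and the hindered oxime or imine may resist reduction or hydrolysis. Any C8 alkoxide formed alongside could start acyl migration from the C10 oxygen. The fallback avoids the nitronate. Starting from 16, Zn/AcOH reduces the nitro group to the C6β primary amine F5. Condensation with 3,5-di-tert-butyl-1,2-benzoquinone, prototropic shift and hydrolysis with aqueous oxalic acid (biomimetic transamination) then give the ketone, returning to the route at 18.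

**Step 10.** Facial selectivity may be poor if the α-isopropyl group on C8 hinders the α face more than expected, which would give the 6α-alcohol. A slow reduction would also leave time for dehydration of the β-ketol. The fallback changes from substrate control to reagent control. Starting from 18, a Corey–Bakshi–Shibata reduction (oxazaborolidine catalyst with BH3·SMe2) is run with the catalyst enantiomer matched to α-face delivery; it distinguishes the quaternary C5 side from the CH2 side of the ketone. It returns to the route at 19 and makes no compound beyond those of the route (entry F0).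

## Further compounds

F1 | step 5 | 2-(2-nitroethyl)-2-(propan-2-yl)-1,3-dioxolane | CC(C)C1(CC[N+](=O)[O-])OCCO1
F2 | step 5 | dioxolane-protected Michael adduct, 3,6-dimethyl-6-{1-nitro-2-[2-(propan-2-yl)-1,3-dioxolan-2-yl]ethyl}cyclohept-2-en-1-one (C5 and C6 as in 10) | CC1=CC(=O)C[C@](C)([C@@H](CC2(C(C)C)OCCO2)[N+](=O)[O-])CC1
F3 | step 6 | tris(trimethylsilyl) derivative of 11 (C10 silyl dienol ether with C10=C11 and C2=C3, C8 silyl ether, C6 silyl nitronate) | CC1=CC[C@@]2(C)C(=[N+]([O-])O[Si](C)(C)C)C[C@@](O[Si](C)(C)C)(C(C)C)[C@@H]2C(O[Si](C)(C)C)=C1
F4 | step 7 | 10β-alcohol, C10 epimer of 14 | CC1=CC[C@@]2(C)[C@H]([N+](=O)[O-])C[C@@](O)(C(C)C)[C@@H]2[C@H](O)C1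
F5 | step 9 | C6β primary amine corresponding to 16 | CC1=CC[C@@]2(C)[C@H](N)C[C@@](O)(C(C)C)[C@@H]2[C@@H](OC(=O)c2ccc(OCC=C)cc2)C1
F0 | step 10 | none | none
A1 | alternative 1 | (7E,9E)-1-chloro-6-[(tert-butyldimethylsilyl)oxy]-7-methyl-4-(propan-2-yl)-4-[(triethylsilyl)oxy]undeca-7,9-dien-2-one, C4 and C6 configured as C8 and C6 of A2 | ClCC(=O)C[C@](O[Si](CC)(CC)CC)(C(C)C)C[C@@H](O[Si](C)(C)C(C)(C)C)/C(C)=C/C=C/C
A2 | alternative 1 | bicyclo[5.3.0]dec-3-en-10-one with C2 methyl stereocentre, C6 tert-butyldimethylsilyl ether and C8 triethylsilyl ether (analysis numbering) | C[C@H]1C=C[C@@]2(C)[C@H](O[Si](C)(C)C(C)(C)C)C[C@@](O[Si](CC)(CC)CC)(C(C)C)[C@@H]2C(=O)C1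
A3 | alternative 2 | cyclopentane with (Z)-3-iodobut-2-enyl arm on C5 and C10 4-methoxybenzyl ether whose C11 arm ends in a 1,3-dioxoisoindolin-2-yl ester (analysis numbering) | C/C(I)=C/C[C@@]1(C)[C@H](O[Si](C)(C)C(C)(C)C)C[C@@](O)(C(C)C)[C@@H]1[C@@H](OCc1ccc(OC)cc1)CC(=O)ON1C(=O)c2ccccc2C1=O
A4 | alternative 2 | bicyclic core with C10 4-methoxybenzyl ether, C6 tert-butyldimethylsilyl ether and free C8 hydroxyl | CC1=CC[C@@]2(C)[C@H](O[Si](C)(C)C(C)(C)C)C[C@@](O)(C(C)C)[C@@H]2[C@@H](OCc2ccc(OC)cc2)C1
A5 | alternative 3 | cycloheptene diazoketone: C5 bears methyl and diazoacetyl, C9 bears the 2-methyl-1-[(triethylsilyl)oxy]propyl side chain, C10 bears the silylated 4-hydroxybenzoate (analysis numbering) | CC1=CC[C@@](C)(C(=O)C=[N+]=[N-])[C@H]([C@H](O[Si](CC)(CC)CC)C(C)C)[C@@H](OC(=O)c2ccc(O[Si](C)(C)C(C)(C)C)cc2)C1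
A6 | alternative 3 | bicyclic C6 ketone with C8 triethylsilyl ether and C10 4-[(tert-butyldimethylsilyl)oxy]benzoate | CC1=CC[C@@]2(C)C(=O)C[C@@](O[Si](CC)(CC)CC)(C(C)C)[C@@H]2[C@@H](OC(=O)c2ccc(O[Si](C)(C)C(C)(C)C)cc2)C1
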